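**Plan**

1. Numbering (germacrane): C1 ketone, C2=C3 furanone alkene, C4 (methyl C15), C5–C9, C10 (methyl C14; the ether oxygen bridges C3 and C10), C11 carrying C12 (lactone carbonyl) and C13 (CH2Cl).
2. Retrosynthetic cuts, latest first: C13–Cl (through the 11,13-epoxide), the O8–tigloyl bond, the lactone C6–O bond, C8–O/C9–O, C8=C9, the furanone O–C3 bond, C1–C2, C4–C5, C11–C13 and C7–C8.
3. Feature used: on the ten-membered carbocycle C1–C10, bridged by the furanone oxygen between C3 and C10, the C12 carboxyl of the C7 side chain lies γ to the C6 methylene (C12–C11–C7–C6), so the free acid can pass its own oxygen to C6 and close the γ-lactone.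
4. Forward order: the C5–C8/C11–C13 chain is made first, extended to C2–C4 by propargylation and joined at C1–C2 to the C10 unit; rings then arise in the order furanone, ten-membered carbocycle, γ-lactone, transient 11,13-epoxide.
5. C13 is carried from step 6 as a chloromethyl branch, so the exocyclic methylene is later unveiled by loss of HCl and not by lactone enolate chemistry (which the γ-acidic C4–H and any C5 acyloxy group would not survive); all three hydroxyls are masked as trifluoroacetates for the key step so that they can be removed by neutral methanolysis.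
6. Stereochemistry: C10 from asymmetric allylic etherification; C7 from Rh/BINAP vinyl addition; C4 and C5 from the (R)-butynyl mesylate (anti propargylation); C8 and C9 from syn osmylation of the Z alkene; C6 from the directed C–H lactonisation; C11 from epoxidation anti to C8.

Key step: step 17

Assumption: the ligand antipodes given for steps 1, 5 and 17 follow the usual facial models and the mirror-image ligand is used if one proves mismatched; C11 is an inconsequential epimer mixture from step 6 until it becomes sp2 in step 20.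

**Route**

Step 1
Reactants: 1 isoprene monoepoxide (2-methyl-2-vinyloxirane, racemic); 2 p-methoxybenzyl alcohol
Product: 3 (2S)-2-[(4-methoxyphenyl)methoxy]-2-methylbut-3-en-1-ol
Conditions: Pd2(dba)3·CHCl3 (1 mol %), (R,R)-DACH-phenyl Trost ligand (3 mol %), Et3B (1 mol %), CH2Cl2, rt
Reagents that add atoms: none
Why: Palladium-catalysed dynamic kinetic asymmetric allylic etherification of a vinyl epoxide (Tsuji–Trost type), in which the equilibrating π-allyl complexes are intercepted by the boron-bound alkoxide at the tertiary terminus and the chiral ligand sets the C10 ether stereocentre.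

Step 2
Reactants: 3 PMB ether alcohol
Product: 5 (2S)-2-[(4-methoxyphenyl)methoxy]-2-methylbut-3-enoic acid, via aldehyde 4 (not isolated)
Conditions: TEMPO (0.2 equiv), PhI(OAc)2 (2.2 equiv), MeCN/H2O (1:1), rt
Reagents that add atoms: water (O)
Why: Oxoammonium (TEMPO) oxidation of the primary alcohol to the aldehyde and, through its hydrate, to the acid; the quaternary α-carbon cannot epimerise and the PMB ether and vinyl group should be inert.

Step 3
Reactants: 5 acid
Product: 7 (2S)-N-methoxy-2-[(4-methoxyphenyl)methoxy]-N,2-dimethylbut-3-enamide, via acyl imidazolide 6 (not isolated)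
Conditions: 1,1'-carbonyldiimidazole, CH2Cl2, rt; then MeNH(OMe)·HCl, rt
Reagents that add atoms: N,O-dimethylhydroxylamine hydrochloride (CNOC.Cl)
Why: Weinreb amide formation by acyl substitution of the acyl imidazolide, a mild activation that should tolerate the hindered α-alkoxy acid.

Step 4
Reactants: 8 tert-butyl acrylate; 9 4,4-diethoxybut-1-ene
Product: 10 tert-butyl (2E)-5,5-diethoxypent-2-enoate
Conditions: second-generation Hoveyda–Grubbs catalyst (H2IMes)Cl2Ru=CH(2-i-PrOC6H4) (2 mol %), CH2Cl2, 40 °C
Reagents that add atoms: none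
Why: Olefin cross-metathesis of an electron-poor acrylate with a terminal alkene, which favours the cross product and the E enoate.

Step 5
Reactants: 10 enoate; 11 potassium vinyltrifluoroborate
Product: 12 tert-butyl (3R)-3-(2,2-diethoxyethyl)pent-4-enoate
Conditions: [Rh(cod)2]BF4 (3 mol %), (S)-BINAP (3.3 mol %), Et3N (2 equiv), toluene/H2O (10:1), 90 °C
Reagents that add atoms: none
Why: Rhodium-catalysed asymmetric conjugate addition of an alkenylboron reagent (Hayashi–Miyaura reaction), in which the vinylrhodium–BINAP complex inserts the E enoate on one face and so sets C7; the bulky tert-butyl ester should help the selectivity.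

Step 6
Reactants: 12 vinyl ester; 13 chloroiodomethane
Product: 15 tert-butyl (2RS,3S)-2-(chloromethyl)-3-(2,2-diethoxyethyl)pent-4-enoate, via lithium enolate 14 (not isolated)
Conditions: LiN(i-Pr)2, THF, −78 °C; then ICH2Cl, −78 to −40 °C
Reagents that add atoms: none
Why: Ester enolate alkylation (SN2 at the iodine-bearing carbon) installs C13 as a chloromethyl branch; the new C11 centre is an epimer mixture of no consequence, and the C3 label changes from R to S by CIP priority only.

Step 7
Reactants: 15 chloromethyl acetal ester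
Product: 16 tert-butyl (2RS,3S)-2-(chloromethyl)-3-(2-oxoethyl)pent-4-enoate
Conditions: PPTS (0.2 equiv), acetone/H2O (9:1), 50 °C
Reagents that add atoms: water (O)
Why: Acid-catalysed acetal hydrolysis under conditions too mild to cleave the tert-butyl ester or displace the chloride.

Step 8
Reactants: 17 (2R)-but-3-yn-2-ol
Product: 18 (2R)-but-3-yn-2-yl methanesulfonate
Conditions: MsCl, Et3N, CH2Cl2, −78 to 0 °C
Reagents that add atoms: methanesulfonyl chloride (CS(=O)(=O)Cl)
Why: O-Sulfonylation of the alcohol, which breaks no bond at the stereocentre and so retains its configuration.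

Step 9
Reactants: 16 aldehyde; 18 mesylate
Product: 20 tert-butyl (2RS,3S,5R,6S)-2-(chloromethyl)-3-ethenyl-5-hydroxy-6-methyloct-7-ynoate, via allenylzinc mesylate 19 (not isolated)
Conditions: Pd(OAc)2 (5 mol %), PPh3 (5 mol %), Et2Zn (3 equiv), THF, −78 to −20 °C; aq. NH4Cl
Reagents that add atoms: none
Why: Marshall propargylation, in which anti SN2' oxidative addition of zerovalent palladium to the mesylate and transmetallation to zinc give a configurationally defined allenylzinc that adds to the aldehyde through a cyclic SE2' transition state, so the anti C4/C5 pair is set by the reagent and not by the remote C7 centre.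

Step 10
Reactants: 20 alkynol; 7 Weinreb amide
Product: 22 tert-butyl (2RS,3S,5R,6S,10S)-2-(chloromethyl)-3-ethenyl-5-hydroxy-10-[(4-methoxyphenyl)methoxy]-6,10-dimethyl-9-oxododec-11-en-7-ynoate, via magnesium alkynide alkoxide 21 (not isolated)
Conditions: i-PrMgCl·LiCl (2.1 equiv), THF, 0 °C to rt; then 7, 0 °C; aq. NH4Cl
Reagents that add atoms: none
Why: Acylation of an alkynylmagnesium reagent by a Weinreb amide, whose chelated tetrahedral adduct prevents over-addition; the magnesium alkoxide of C5–OH and the hindered tert-butyl ester should be spectators.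

Step 11
Reactants: 22 PMB-protected ynone
Product: 23 tert-butyl (2RS,3S,5R,6S,10S)-2-(chloromethyl)-3-ethenyl-5,10-dihydroxy-6,10-dimethyl-9-oxododec-11-en-7-ynoate
Conditions: DDQ (1.3 equiv), CH2Cl2/pH 7 buffer (10:1), 0 °C
Reagents that add atoms: none
Why: Oxidative cleavage of the p-methoxybenzyl ether (hydride abstraction, then hydrolysis of the oxocarbenium ion) frees the tertiary alcohol without acid or base, so the ynone and the propargylic C4–H are not disturbed.

Step 12
Reactants: 23 hydroxy ynone
Product: 24 tert-butyl (2RS,3S,5R,6R)-2-(chloromethyl)-3-ethenyl-6-[(5S)-5-ethenyl-5-methyl-4-oxo-4,5-dihydrofuran-2-yl]-5-hydroxyheptanoate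
Conditions: Ph3PAuNTf2 (3 mol %), CH2Cl2, rt
Reagents that add atoms: none
Why: Gold-catalysed 5-endo-dig cycloisomerisation of an α'-hydroxy ynone, in which the C10 hydroxyl adds to the activated β-carbon C3 and protodeauration gives the 3(2H)-furanone; the label of the methyl-bearing carbon changes from S to R by priority only.

Step 13
Reactants: 24 furanone diene
Product: 25 tert-butyl (4R,5R,7S,8Z,10S,11RS)-13-chloro-5-hydroxy-1-oxo-3,10-epoxygermacra-2,8-dien-12-oate
Conditions: second-generation Grubbs catalyst (H2IMes)(PCy3)Cl2Ru=CHPh (10 mol %, in portions), toluene (0.001 mol/L), 80 °C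
Reagents that add atoms: none
Why: Ring-closing metathesis of the two vinyl groups, driven by loss of ethene, closes the ten-membered carbocycle (a nine-membered ring through the furanone oxygen), in which only the Z C8=C9 alkene is geometrically reasonable.

Step 14
Reactants: 25 Z-cycloalkene
Product: 26 tert-butyl (4R,5R,7R,8S,9S,10S,11RS)-13-chloro-5,8,9-trihydroxy-1-oxo-3,10-epoxygermacr-2-en-12-oate
Conditions: OsO4 (5 mol %), NMO (1.5 equiv), acetone/H2O (5:1), 0 °C to rt
Reagents that add atoms: osmium tetroxide (O=[Os](=O)(=O)=O); N-methylmorpholine N-oxide (C[N+]1([O-])CCOCC1)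
Why: Catalytic syn dihydroxylation (Upjohn conditions) of the only isolated alkene, the vinylogous-ester alkene being deactivated; syn addition to the Z alkene gives the required 8,9 relationship, and attack is expected on the face bearing the ring oxygen and the C6 methylene, away from the C14 methyl and the branched C11 side chain, which makes C8 and C9 both S.

Step 15
Reactants: 26 triol
Product: 27 tert-butyl (4R,5R,7R,8S,9S,10S,11RS)-13-chloro-1-oxo-5,8,9-tris(trifluoroacetoxy)-3,10-epoxygermacr-2-en-12-oate
Conditions: (CF3CO)2O (6 equiv), pyridine (8 equiv), CH2Cl2, −20 to 0 °C; evaporation, short silica plug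
Reagents that add atoms: trifluoroacetic anhydride (O=C(OC(=O)C(F)(F)F)C(F)(F)F)
Why: Exhaustive O-acylation, which makes the C5–H, C8–H and C9–H bonds electron-poor for step 17 and prevents lactonisation of O8 onto C12 when the acid is freed.

Step 16
Reactants: 27 tris(trifluoroacetate) ester
Product: 28 (4R,5R,7R,8S,9S,10S,11RS)-13-chloro-1-oxo-5,8,9-tris(trifluoroacetoxy)-3,10-epoxygermacr-2-en-12-oic acid
Conditions: CF3CO2H/CH2Cl2 (1:3), 0 °C to rt; co-evaporation with toluene
Reagents that add atoms: none
Why: Acidolysis of the tert-butyl ester (loss of isobutene), to which the trifluoroacetates, the alkyl chloride and the furanone are inert, and which needs no aqueous work-up.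

Step 17
Reactants: 28 acid
Product: 29 (4R,5S,6S,7S,8S,9S,10S,11RS)-13-chloro-1-oxo-5,8,9-tris(trifluoroacetoxy)-3,10-epoxygermacr-2-en-12,6-olide
Conditions: [Mn(OTf)2((S,S)-pdp)] (pdp = N,N'-bis(2-pyridylmethyl)-2,2'-bipyrrolidine; 3 × 2 mol %), H2O2 (50% aq., 3 equiv, syringe pump), (CF3)2CHOH, 0 °C
Reagents that add atoms: none
Why: The carboxylic acid binds the divalent manganese catalyst and assists heterolysis of coordinated H2O2 to a high-valent oxomanganese carboxylate, which abstracts a γ-hydrogen from C6 through a seven-membered (1,7) hydrogen-transfer transition state, and the C6 radical is captured by the metal-bound carboxylate, so the lactone oxygen is the substrate's own. The closest known reaction type is the manganese-catalysed carboxylic-acid-directed γ-C(sp3)–H lactonisation of aliphatic acids with H2O2, applied here to a methylene group of an α-branched acid. The γ-lactone (O–C12–C11–C7–C6) closes by C6–O bond formation, formally a 5-exo capture of the C6 radical by the carboxylate oxygen. The new C6 centre is controlled by the ring: with C5–C6–C7–C8 held anti in the oxygen-bridged ten-membered ring, only the C6 hydrogen gauche to C11 can reach the oxo group, and rebound with retention should give the trans-fused (6S) lactone from either C11 epimer. The step needs γ-selectivity for C6 over C8 and tolerance of the furanone alkene and the allylic C4–H: the trifluoroacetates switch off C8–H (the other γ-hydrogen) as well as C5–H and C9–H, the chloromethyl hydrogens are β and electron-poor, and the vinylogous-ester alkene and C4–H are electron-poor and further deactivated by hydrogen bonding in (CF3)2CHOH, while intramolecular delivery should outrun intermolecular oxidation.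

Step 18
Reactants: 29 lactone tris(trifluoroacetate)
Product: 30 (4R,5S,6S,7R,8S,9S,10S,11RS)-13-chloro-5,8,9-trihydroxy-1-oxo-3,10-epoxygermacr-2-en-12,6-olide
Conditions: MeOH, 40 °C; evaporation
Reagents that add atoms: none
Why: Neutral methanolysis (transesterification) of the three activated trifluoroacetates; with no base present the lactone should not migrate to O8, C4–H is not touched and the chloride is not eliminated (the C7 label changes by priority only).

Step 19
Reactants: 30 triol lactone; 31 tigloyl chloride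
Product: 32 (4R,5S,6S,7S,8S,9S,10S,11RS)-13-chloro-5,9-dihydroxy-8-[(2E)-2-methylbut-2-enoyloxy]-1-oxo-3,10-epoxygermacr-2-en-12,6-olide
Conditions: Ph2BOCH2CH2NH2 (10 mol %), i-Pr2NEt (1.5 equiv), MeCN, 0 °C to rt
Reagents that add atoms: none
Why: Borinic-acid-catalysed regioselective monoacylation of a cis-1,2-diol, in which the tetracoordinate borinate of the C8/C9 diol should be acylated at the less hindered O8 (O9 is neopentylic, next to quaternary C10) while the isolated C5–OH is not activated.

Step 20
Reactants: 32 8-O-tiglate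
Product: 34 (4R,5S,6S,7S,8S,9S,10S,11R)-11,13-epoxy-5,9-dihydroxy-8-[(2E)-2-methylbut-2-enoyloxy]-1-oxo-3,10-epoxygermacr-2-en-12,6-olide, via methylene lactone 33 (not isolated)
Conditions: DBU (2.5 equiv), t-BuOOH (5 equiv, in decane), CH2Cl2, 0 °C
Reagents that add atoms: tert-butyl hydroperoxide (CC(C)(C)OO)
Why: E1cB loss of HCl from either C11 epimer unveils the α-methylene lactone, which undergoes Weitz–Scheffer nucleophilic epoxidation at the most electrophilic alkene; the lactone enolate closes onto oxygen on the face anti to C8 (syn to H7), which places the C11 oxygen as in the target.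

Step 21
Reactants: 34 spiro-epoxide
Product: 35 (4R,5S,6S,7S,8S,9S,10S,11S)-13-chloro-5,9,11-trihydroxy-8-[(2E)-2-methylbut-2-enoyloxy]-1-oxo-3,10-epoxygermacr-2-en-12,6-olide (CNP0340393.1)
Conditions: HCl (1 mol/L in Et2O, 1.5 equiv), CH2Cl2, −20 to 0 °C
Reagents that add atoms: hydrogen chloride (Cl)
Why: Acid-promoted SN2 opening of the glycidic-type spiro-epoxide by chloride at the primary C13 (C11 is tertiary and next to the carbonyl), so the C11–O bond and its configuration are kept and the chlorohydrin results.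

**Compound list**

1 | isoprene monoepoxide (2-methyl-2-vinyloxirane, racemic) | CC1(C=C)CO1 | starting material
2 | 4-methoxybenzyl alcohol | COc1ccc(CO)cc1 | starting material
3 | (2S)-2-[(4-methoxyphenyl)methoxy]-2-methylbut-3-en-1-ol | OC[C@@](C)(OCc1ccc(OC)cc1)C=C | intermediate
4 | (2S)-2-[(4-methoxyphenyl)methoxy]-2-methylbut-3-enal (not isolated) | O=C[C@@](C)(OCc1ccc(OC)cc1)C=C | intermediate
5 | (2S)-2-[(4-methoxyphenyl)methoxy]-2-methylbut-3-enoic acid | OC(=O)[C@@](C)(OCc1ccc(OC)cc1)C=C | intermediate
6 | (2S)-1-(imidazol-1-yl)-2-[(4-methoxyphenyl)methoxy]-2-methylbut-3-en-1-one (not isolated) | O=C(n1ccnc1)[C@@](C)(OCc1ccc(OC)cc1)C=C | intermediate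
7 | (2S)-N-methoxy-2-[(4-methoxyphenyl)methoxy]-N,2-dimethylbut-3-enamide | CON(C)C(=O)[C@@](C)(OCc1ccc(OC)cc1)C=C | intermediate
8 | tert-butyl acrylate | C=CC(=O)OC(C)(C)C | starting material
9 | 4,4-diethoxybut-1-ene | C=CCC(OCC)OCC | starting material
10 | tert-butyl (2E)-5,5-diethoxypent-2-enoate | CCOC(OCC)C/C=C/C(=O)OC(C)(C)C | intermediate
11 | potassium vinyltrifluoroborate | C=C[B-](F)(F)F.[K+] | starting material
12 | tert-butyl (3R)-3-(2,2-diethoxyethyl)pent-4-enoate | C=C[C@@H](CC(=O)OC(C)(C)C)CC(OCC)OCC | intermediate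
13 | chloroiodomethane | ClCI | starting material
14 | lithium enolate of 12, lithium 1-tert-butoxy-3-(2,2-diethoxyethyl)penta-1,4-dien-1-olate with C3 arranged as in 12 (not isolated) | C=C[C@@H](C=C(O[Li])OC(C)(C)C)CC(OCC)OCC | intermediate
15 | tert-butyl (2RS,3S)-2-(chloromethyl)-3-(2,2-diethoxyethyl)pent-4-enoate | C=C[C@@H](C(CCl)C(=O)OC(C)(C)C)CC(OCC)OCC | intermediate
16 | tert-butyl (2RS,3S)-2-(chloromethyl)-3-(2-oxoethyl)pent-4-enoate | C=C[C@@H](C(CCl)C(=O)OC(C)(C)C)CC=O | intermediate
17 | (2R)-but-3-yn-2-ol | C#C[C@@H](C)O | starting material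
18 | (2R)-but-3-yn-2-yl methanesulfonate | C#C[C@@H](C)OS(C)(=O)=O | intermediate
19 | (P)-buta-1,2-dien-1-ylzinc methanesulfonate (not isolated) | CS(=O)(=O)O[Zn]C([H])=[C@@]=C([H])C | intermediate
20 | tert-butyl (2RS,3S,5R,6S)-2-(chloromethyl)-3-ethenyl-5-hydroxy-6-methyloct-7-ynoate | C#C[C@H](C)[C@H](O)C[C@H](C(CCl)C(=O)OC(C)(C)C)C=C | intermediate
21 | chloromagnesium alkoxide and alkynylmagnesium chloride of 20 (not isolated) | Cl[Mg]C#C[C@H](C)[C@H](O[Mg]Cl)C[C@H](C(CCl)C(=O)OC(C)(C)C)C=C | intermediate
22 | tert-butyl (2RS,3S,5R,6S,10S)-2-(chloromethyl)-3-ethenyl-5-hydroxy-10-[(4-methoxyphenyl)methoxy]-6,10-dimethyl-9-oxododec-11-en-7-ynoate | C=C[C@](C)(OCc1ccc(OC)cc1)C(=O)C#C[C@H](C)[C@H](O)C[C@H](C(CCl)C(=O)OC(C)(C)C)C=C | intermediate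
23 | tert-butyl (2RS,3S,5R,6S,10S)-2-(chloromethyl)-3-ethenyl-5,10-dihydroxy-6,10-dimethyl-9-oxododec-11-en-7-ynoate | C=C[C@](C)(O)C(=O)C#C[C@H](C)[C@H](O)C[C@H](C(CCl)C(=O)OC(C)(C)C)C=C | intermediate
24 | tert-butyl (2RS,3S,5R,6R)-2-(chloromethyl)-3-ethenyl-6-[(5S)-5-ethenyl-5-methyl-4-oxo-4,5-dihydrofuran-2-yl]-5-hydroxyheptanoate | C=C[C@]1(C)OC(=CC1=O)[C@H](C)[C@H](O)C[C@H](C(CCl)C(=O)OC(C)(C)C)C=C | intermediate
25 | tert-butyl (4R,5R,7S,8Z,10S,11RS)-13-chloro-5-hydroxy-1-oxo-3,10-epoxygermacra-2,8-dien-12-oate | ClCC(C(=O)OC(C)(C)C)[C@H]1C[C@@H](O)[C@@H](C)C2=CC(=O)[C@@](C)(O2)/C=C\1 | intermediate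
26 | tert-butyl (4R,5R,7R,8S,9S,10S,11RS)-13-chloro-5,8,9-trihydroxy-1-oxo-3,10-epoxygermacr-2-en-12-oate | O[C@H]1[C@@H](C(CCl)C(=O)OC(C)(C)C)C[C@@H](O)[C@@H](C)C2=CC(=O)[C@@](C)(O2)[C@H]1O | intermediate
27 | tert-butyl (4R,5R,7R,8S,9S,10S,11RS)-13-chloro-1-oxo-5,8,9-tris(trifluoroacetoxy)-3,10-epoxygermacr-2-en-12-oate | FC(F)(F)C(=O)O[C@H]1[C@@H](C(CCl)C(=O)OC(C)(C)C)C[C@@H](OC(=O)C(F)(F)F)[C@@H](C)C2=CC(=O)[C@@](C)(O2)[C@H]1OC(=O)C(F)(F)F | intermediate
28 | (4R,5R,7R,8S,9S,10S,11RS)-13-chloro-1-oxo-5,8,9-tris(trifluoroacetoxy)-3,10-epoxygermacr-2-en-12-oic acid (key-step precursor) | FC(F)(F)C(=O)O[C@H]1[C@@H](C(CCl)C(O)=O)C[C@@H](OC(=O)C(F)(F)F)[C@@H](C)C2=CC(=O)[C@@](C)(O2)[C@H]1OC(=O)C(F)(F)F | intermediate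
29 | (4R,5S,6S,7S,8S,9S,10S,11RS)-13-chloro-1-oxo-5,8,9-tris(trifluoroacetoxy)-3,10-epoxygermacr-2-en-12,6-olide (key-step product) | FC(F)(F)C(=O)O[C@H]1[C@@H]2[C@H](OC(=O)C2CCl)[C@@H](OC(=O)C(F)(F)F)[C@@H](C)C2=CC(=O)[C@@](C)(O2)[C@H]1OC(=O)C(F)(F)F | intermediate
30 | (4R,5S,6S,7R,8S,9S,10S,11RS)-13-chloro-5,8,9-trihydroxy-1-oxo-3,10-epoxygermacr-2-en-12,6-olide | O[C@H]1[C@@H]2[C@H](OC(=O)C2CCl)[C@@H](O)[C@@H](C)C2=CC(=O)[C@@](C)(O2)[C@H]1O | intermediate
31 | tigloyl chloride, (2E)-2-methylbut-2-enoyl chloride | C/C=C(\C)C(Cl)=O | starting material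
32 | (4R,5S,6S,7S,8S,9S,10S,11RS)-13-chloro-5,9-dihydroxy-8-[(2E)-2-methylbut-2-enoyloxy]-1-oxo-3,10-epoxygermacr-2-en-12,6-olide | C/C=C(\C)C(=O)O[C@H]1[C@@H]2[C@H](OC(=O)C2CCl)[C@@H](O)[C@@H](C)C2=CC(=O)[C@@](C)(O2)[C@H]1O | intermediate
33 | (4R,5S,6S,7S,8S,9S,10S)-5,9-dihydroxy-8-[(2E)-2-methylbut-2-enoyloxy]-1-oxo-3,10-epoxygermacra-2,11(13)-dien-12,6-olide (not isolated) | C/C=C(\C)C(=O)O[C@H]1[C@@H]2[C@H](OC(=O)C2=C)[C@@H](O)[C@@H](C)C2=CC(=O)[C@@](C)(O2)[C@H]1O | intermediate
34 | (4R,5S,6S,7S,8S,9S,10S,11R)-11,13-epoxy-5,9-dihydroxy-8-[(2E)-2-methylbut-2-enoyloxy]-1-oxo-3,10-epoxygermacr-2-en-12,6-olide | C/C=C(\C)C(=O)O[C@H]1[C@@H]2[C@H](OC(=O)[C@]23CO3)[C@@H](O)[C@@H](C)C2=CC(=O)[C@@](C)(O2)[C@H]1O | intermediate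
35 | (4R,5S,6S,7S,8S,9S,10S,11S)-13-chloro-5,9,11-trihydroxy-8-[(2E)-2-methylbut-2-enoyloxy]-1-oxo-3,10-epoxygermacr-2-en-12,6-olide (CNP0340393.1) | C/C=C(\C)C(=O)O[C@H]1[C@@H]2[C@H](OC(=O)[C@]2(O)CCl)[C@@H](O)[C@@H](C)C2=CC(=O)[C@@](C)(O2)[C@H]1O | target

**Step count and risks**

Total step count: 21. Longest linear sequence: 17 steps (steps 4–7 and 9–21, from tert-butyl acrylate 8).

Steps most likely to fail:

Step 17 (C–H lactonisation). What may go wrong: oxidation of the furanone enol-ether alkene or of the allylic C4–H, loss of trifluoroacetate in the aqueous peroxide medium, or no hydrogen abstraction at a C6 methylene that is flanked by two electron-poor carbons. The fallback replaces metal-oxo chemistry by a radical 1,5-hydrogen transfer; it sets out from acid 28 and returns at lactone 29. Oxalyl chloride converts 28 into the acid chloride F1, and hexamethyldisilazane followed by a methanol quench gives the primary amide F2 without a nucleophilic amine that would cleave the trifluoroacetates. PhI(OAc)2 and I2 under visible light form the N-iodoamide, whose amidyl radical abstracts the C6 hydrogen through a six-membered transition state (Hofmann–Löffler–Freytag type). The resulting C6 iodide is displaced by the amide oxygen to give the iminolactone F3, which dilute aqueous HCl hydrolyses to 29.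

Step 13 (ring-closing metathesis). What may go wrong: oligomerisation or no closure, because the bicyclic transition state is strained and the C10 vinyl group sits on a quaternary carbon. The fallback reverses the order of ring formation; it sets out from hydroxy ynone 23 and returns at 25. The more flexible open-chain diene 23 is cyclised with the same ruthenium catalyst at high dilution to the ten-membered Z-cycloalkenynone F4, and the gold-catalysed 5-endo-dig cyclisation of step 12 is then run transannularly to bridge C3 and C10 and give 25.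

Step 14 (dihydroxylation). What may go wrong: osmylation on the other face of the Z alkene (giving the 8R,9R diol), or competing oxidation of the furanone alkene. The fallback is a Woodward cis-hydroxylation, which places the diol on the face opposite to the one the electrophile attacks; it sets out from 25 and returns at 26. I2 and AgOAc in wet acetic acid give, through the trans-iodo acetate and the bridged acetoxonium ion, the cis-hydroxy acetate F5 (drawn as the 8-acetate), and K2CO3 in methanol at 0 °C removes the acetate to give 26.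

Further compounds
F1 | step 17 | (4R,5R,7R,8S,9S,10S,11RS)-13-chloro-1-oxo-5,8,9-tris(trifluoroacetoxy)-3,10-epoxygermacr-2-en-12-oyl chloride | FC(F)(F)C(=O)O[C@H]1[C@@H](C(CCl)C(Cl)=O)C[C@@H](OC(=O)C(F)(F)F)[C@@H](C)C2=CC(=O)[C@@](C)(O2)[C@H]1OC(=O)C(F)(F)F
F2 | step 17 | (4R,5R,7R,8S,9S,10S,11RS)-13-chloro-1-oxo-5,8,9-tris(trifluoroacetoxy)-3,10-epoxygermacr-2-en-12-amide | FC(F)(F)C(=O)O[C@H]1[C@@H](C(CCl)C(N)=O)C[C@@H](OC(=O)C(F)(F)F)[C@@H](C)C2=CC(=O)[C@@](C)(O2)[C@H]1OC(=O)C(F)(F)F
F3 | step 17 | (4R,5S,6S,7S,8S,9S,10S,11RS)-13-chloro-12-imino-1-oxo-5,8,9-tris(trifluoroacetoxy)-3,10:6,12-diepoxygermacr-2-ene (iminolactone) | FC(F)(F)C(=O)O[C@H]1[C@@H]2[C@H](OC(=N)C2CCl)[C@@H](OC(=O)C(F)(F)F)[C@@H](C)C2=CC(=O)[C@@](C)(O2)[C@H]1OC(=O)C(F)(F)F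
F4 | step 13 | tert-butyl (4S,5R,7S,8Z,10S,11RS)-13-chloro-5,10-dihydroxy-1-oxogermacr-8-en-2-yn-12-oate | ClCC(C(=O)OC(C)(C)C)[C@H]1C[C@@H](O)[C@@H](C)C#CC(=O)[C@@](C)(O)/C=C\1
F5 | step 14 | tert-butyl (4R,5R,7R,8S,9S,10S,11RS)-8-acetoxy-13-chloro-5,9-dihydroxy-1-oxo-3,10-epoxygermacr-2-en-12-oate | CC(=O)O[C@H]1[C@@H](C(CCl)C(=O)OC(C)(C)C)C[C@@H](O)[C@@H](C)C2=CC(=O)[C@@](C)(O2)[C@H]1O
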